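Take the ratio g of the rate constant of link formation to the dissolution coefficient of the crystals, 0.742 /M, the overhang factor. While crystals stand and links form slowly enough for them to keep up, the free links sit above their solubility by an overhang h = g·A·B, where A and B are the concentrations of first and second end groups.

in all of them: solid first end groups 0.30 M; second end groups 0.330 M; third end groups 0.0750 M; time 10 d

|  | protic impurity |
|---|---|
| autumn | 0.00200 M |
| noon | 0.00600 M |
| dawn | 0.0150 M |
| summer | 0.0500 M |
| winter | 0.150 M |

    solid first end groups ⇌ first end groups, rate k1*(cs1 - [first end groups]) while solid is left; crystals form when [first end groups] > cs1 (cs1 = 0.15 M, k1 = 0.0016 /min)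
    first end groups + second end groups → links (k2 = 0.0023 /M/min)
    crystals ⇌ links, rate k3*(cs3 - [links]) while solid is left; crystals form when [links] > cs3 (cs3 = 34 mM, k3 = 0.0031 /min)
    second end groups + third end groups → links of the second sort (k4 = 0.0013 /M/min)
    third end groups + protic impurity → quenched substrate (k5 = 2.2 × 10⁻⁴ /M/min)

- links is meant together with its crystals
- solid, in amounts per volume of the solution: solid first end groups, crystals
- at the start none of the solid first end groups is in solution
- the concentration of links that is asked is that of its free form alone
- "hardly changes" means that all values lie within two and a half points (for a concentration: within two and a half percent of the largest)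
- run time (autumn): 10 d

- [links] (only what is free in solution) at the end for autumn, noon, dawn, summer, winter, in this order
- how that number moves from the first to the last of them (falls, then rises / hardly changes / rises all the way / falls all the way / rises, then falls)

I climb the ladder by half-times. Crystals answer in 0.155 d, faster than the solid dissolves (0.301 d) or first end groups meet a full charge of B (0.63 d, autumn).

On that early rung, A at its solubility and B at its charge give an overhang of 0.0367 M, about as large as the solubility of links, 34 mM, so I expect free links to stand high at first.

The next rung is set by B, the limiting reagent: A and third end groups together are charged 0.0450 M (call it D) above B. So B's tail has a half-time near 4.65 d, far slower than the crystals, and the overhang can follow g·A·B from moment to moment.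

The top rung is the quench, with a half-life of 1100 d for third end groups in autumn, against a run of 10 d. Even in winter, at the start, step 4 takes third end groups 13.0 times as fast as the impurity does. I therefore leave the impurity out and count third end groups as if they were first end groups, which gives one second-order tail:

B/(B + D) = cB/(cB + D) · exp(−k·D·t) = 0.198

B = D·u/(1 − u) = 0.0111 M

h = g·B·(B + D) = 4.63 × 10⁻⁴ M

Here k is the rate constant of link formation, cB the charge of B, t the run time and u the left side of the first line. With the impurity left out, my reckoning gives one value for the row, 0.0345 M. The whole overhang is a small share of the solubility, 1.36 %, inside the margin, so I expect the row to hardly change.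

The forecast gives 0.0349 M, 0.0349 M, 0.035 M, 0.0351 M, 0.0354 M, shape hardly changes, because “the free concentration sits just above the 34 mM solubility”. Its values stand above mine, and they rise slightly where mine stay flat.

The flask gives 0.0346 M, 0.0346 M, 0.0346 M, 0.0346 M, 0.0346 M: hardly changes. In autumn, dissolved links are made at 0.947 of the rate at which they are used at 10.0 d. With autumn's simulated A and B, the overhang factor gives 5.51 × 10⁻⁴ M. With winter's it gives 5.86 × 10⁻⁴ M. For the forecast's shape to fail, these two flasks would have to part by more than 8.65 × 10⁻⁴ M, but winter's overhang stands 3.47 × 10⁻⁵ M above autumn's.

The constants used here are those of an exercise; the run is a simulation.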